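**Retrosynthetic overview**
1. The appended lactone is made last: Friedel–Crafts acylation of the free pyrrole α-carbon C3 with an (S)-methylsuccinic half ester (C20 from the chiral pool), then CBS reduction of the C18 ketone and lactonization.
2. The fused lactone comes from a C11 ketone flanked by C10 (ethyl) and C12 (CH2CO2Me): equatorial hydride attack gives the axial C11–O, which lactonizes; C15 is added by enolate methylation and C13 is then inverted by kinetic protonation.
3. The cyclohexane ring is made in one operation from (E)-1-nitrobut-1-ene and the flat, achiral bicyclic enal 6: bonds C9–C10 and C11–C12 form in an amine-catalysed, enantioselective [4+2] cycloaddition of a pyrrole-2,3-quinodimethane generated in situ; the nitro group is the latent C11 ketone.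
4. Enabling feature: the azepine methylene C9 sits on pyrrole C9a, and the pyrrole bond C9a=C1 continues through C12=C13 to the C14 carbonyl (the future lactone carbonyl, held at the aldehyde level). C9–H is therefore the vinylogous ε-C–H of an enal, and its trienamine is the diene C9=C9a–C1=C12. C10 and C12 end up α to the C11 ketone and are equilibrated against C9, the one centre the catalyst has to set.
5. Enal 6: N-alkylation of 1H-pyrrole-3-carbaldehyde, radical closure of the azepine ring, Wittig extension. Ring order: pyrrole (bought), azepine, cyclohexane, fused lactone, appended lactone.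

Key step: step 5

Numbering used below: pyrrole C1, C2, C3, N4, C9a; azepine N4, C5–C9, C9a; cyclohexane C1, C9a, C9, C10, C11, C12; ethyl C16–C17 on C10; fused lactone C11–O–C14(=O)–C13–C12 with methyl C15 on C13; appended lactone C18 (on C3), C19, C20 (methyl C22), C21(=O), O. Target: 9R,10R,11R,12S,13S,18R,20S.

Assumption: (R)-diphenylprolinol trimethylsilyl ether is taken to expose the diene face that leads to the 9R series, by analogy with this catalyst class in trienamine cycloadditions; if the adduct proves to be 9S, the (S)-catalyst is used and nothing else changes.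

**Route**

Step 1
Reactants: 1 1H-pyrrole-3-carbaldehyde; 2 1,5-dibromopentane
Product: 3 1-(5-bromopentyl)-1H-pyrrole-3-carbaldehyde
Conditions: NaH, DMF, 0 °C; then 2 (4 equiv), 0 °C to rt
Reagents that add atoms: 2 1,5-dibromopentane, BrCCCCCBr
Why: SN2 N-alkylation of the sodium pyrrolide, with excess dibromide so that the second C–Br bond stays free.

Step 2
Reactants: 3 1-(5-bromopentyl)-1H-pyrrole-3-carbaldehyde
Product: 4 6,7,8,9-tetrahydro-5H-pyrrolo[1,2-a]azepine-1-carbaldehyde
Conditions: Bu3SnH (1.5 equiv, syringe pump), AIBN (2 equiv, in portions), PhMe (0.01 M), 110 °C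
Reagents that add atoms: none
Why: Bu3SnH-mediated oxidative radical cyclization (homolytic aromatic substitution) in which the primary radical closes the seven-membered ring onto the pyrrole carbon next to the formyl-bearing carbon, where the adduct radical is stabilized by the CHO group, and loss of H restores the pyrrole.

Step 3
Reactants: 4 6,7,8,9-tetrahydro-5H-pyrrolo[1,2-a]azepine-1-carbaldehyde; 5 (triphenyl-λ5-phosphanylidene)acetaldehyde
Product: 6 (2E)-3-(6,7,8,9-tetrahydro-5H-pyrrolo[1,2-a]azepin-1-yl)prop-2-enal
Conditions: 5 (1.0 equiv), PhMe, 80 °C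
Reagents that add atoms: 5 (triphenyl-λ5-phosphanylidene)acetaldehyde, O=CC=P(c1ccccc1)(c1ccccc1)c1ccccc1
Why: Wittig olefination with a formyl-stabilized ylide, which should give the (E)-enal and brings in C13 and C14.

Step 4
Reactants: 7 propanal; 8 nitromethane
Product: 10 (1E)-1-nitrobut-1-ene, via 1-nitrobutan-2-ol 9 (not isolated)
Conditions: 8 (5 equiv), Et3N (0.1 equiv), 0 °C to rt; then CH2Cl2, MsCl, Et3N (2.2 equiv), 0 °C
Reagents that add atoms: 8 nitromethane, C[N+](=O)[O-]
Why: Henry reaction followed by mesylation and E1cB elimination, which should give the thermodynamically favoured (E)-nitroalkene.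

Step 5
Reactants: 6 (2E)-3-(6,7,8,9-tetrahydro-5H-pyrrolo[1,2-a]azepin-1-yl)prop-2-enal; 10 (1E)-1-nitrobut-1-ene
Product: 12 nitro aldehyde (9R,10S,11R,12R), via pyrrole-2,3-quinodimethane trienamine 11 (not isolated)
Conditions: 6 (1.3 equiv), 10 (1.0 equiv), (R)-diphenylprolinol trimethylsilyl ether (20 mol%), PhCO2H (20 mol%), CHCl3, 25–40 °C
Reagents that add atoms: 10 (1E)-1-nitrobut-1-ene, CC/C=C/[N+](=O)[O-]
Why: Condensation of the amine with enal 6 gives the iminium ion, and loss of the C9 proton, which is vinylogous to the iminium carbon through C12=C13 and the pyrrole bond C1=C9a, gives trienamine 11, a HOMO-raised pyrrole-2,3-quinodimethane whose diene C9=C9a–C1=C12 adds to the nitroalkene with C9 bonding to the β-carbon (C10) and C12 to the nitro-bearing carbon (C11), after which enamine hydrolysis returns the catalyst and the aldehyde. The closest known reaction type is the amine-catalysed [4+2] cycloaddition of nitroalkenes with indole- and pyrrole-2,3-quinodimethanes generated from 2-methyl-3-(2-formylvinyl) heteroarenes; here the 2-alkyl donor is the azepine methylene. The cyclohexane ring closes in an intermolecular [4+2] cycloaddition (if the bonds form one after the other, a Michael addition followed by a 6-exo-trig addition of the nitronate to the regenerated iminium ion), driven by the return of pyrrole aromaticity. C9 is set by the catalyst, whose diphenyl(silyloxy)methyl group blocks one face of the planar diene; C10 and C11 are trans because the (E)-alkene geometry is kept; C12 is cis to C8 because both are outside substituents of a diene attacked on one face; the exo position of the nitro group puts the ethyl group cis to C8. Only C9 has to survive, since C11 becomes a carbonyl and C10 and C12 are equilibrated in step 7, so other C10–C12 diastereomers converge there. The step needs attack at the remote C9 (not C13 or the pyrrole C3–H) and a single addition of 10: the first is secured by rearomatization of the pyrrole in the C9 pathway and by the deactivation of the pyrrole by the conjugated iminium group, the second by using 10 as the limiting reagent with a β-branched product aldehyde.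

Step 6
Reactants: 12 nitro aldehyde (9R,10S,11R,12R); 13 methanol
Product: 14 nitro methyl ester (9R,10S,11R,12R)
Conditions: 1,4-dimethyl-1,2,4-triazolium iodide (5 mol%), DBU (0.2 equiv), 3,3',5,5'-tetra-tert-butyldiphenoquinone (1.1 equiv), 13 (5 equiv), THF, rt
Reagents that add atoms: 13 methanol, CO
Why: NHC-catalysed oxidative esterification, in which the acyl azolium formed by oxidation of the carbene–aldehyde adduct is trapped by methanol and no electrophilic oxidant meets the electron-rich pyrrole.

Step 7
Reactants: 14 nitro methyl ester (9R,10S,11R,12R); 15 water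
Product: 17 keto ester (9R,10R,12S), via (10S,12R)-keto ester 16 (not isolated)
Conditions: NaOMe (1.1 equiv), MeOH, 0 °C; then TiCl3 (4 equiv, aq.), NH4OAc buffer (pH 5–6), rt; crude ketone in PhMe, DBU (0.3 equiv), rt, under Ar
Reagents that add atoms: 15 water, O
Why: Nef reaction in its reductive variant (the nitronate is reduced by trivalent titanium to the imine, which is hydrolysed) unmasks the C11 ketone, and DBU then equilibrates the two α-centres C10 and C12 to the all-equatorial arrangement (ethyl trans to C8, CH2CO2Me cis to ethyl), which is the relative configuration of the target.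

Step 8
Reactants: 17 keto ester (9R,10R,12S)
Product: 18 tetracyclic lactone (9R,10R,11R,12S)
Conditions: LiBH(s-Bu)3 (1.2 equiv), THF, −78 °C to 0 °C; then H2O
Reagents that add atoms: none
Why: The bulky hydride should attack the 2,6-diequatorially substituted cyclohexanone from the equatorial direction to give the axial C11 alkoxide, cis to both neighbours, which closes the cis-fused γ-lactone on the C14 methyl ester.

Step 9
Reactants: 18 tetracyclic lactone (9R,10R,11R,12S); 19 iodomethane
Product: 20 13R-methyl lactone (9R,10R,11R,12S,13R)
Conditions: LiN(i-Pr)2 (1.1 equiv), THF, −78 °C; then 19 (1.5 equiv), −78 to −40 °C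
Reagents that add atoms: 19 iodomethane, CI
Why: Lactone enolate alkylation from the convex face of the cis-fused bicycle (the face of H-11 and H-12) should give the exo methyl group, i.e. the C13 epimer of what is needed, and any endo isomer formed converges in step 10.

Step 10
Reactants: 20 13R-methyl lactone (9R,10R,11R,12S,13R)
Product: 21 13S-methyl lactone (9R,10R,11R,12S,13S)
Conditions: LiN(i-Pr)2 (1.5 equiv), THF, −78 °C; then 2,6-di-tert-butyl-4-methylphenol (3 equiv) in THF, −78 °C
Reagents that add atoms: none
Why: Kinetic protonation of the lactone enolate by a bulky proton donor from the same convex face should place H exo and the methyl group endo (cis to C1), the configuration of the target.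

Step 11
Reactants: 22 dimethyl (2S)-2-methylbutanedioate; 15 water
Product: 23 (3S)-4-methoxy-3-methyl-4-oxobutanoic acid
Conditions: pig liver esterase, 0.1 M phosphate buffer (pH 7), rt
Reagents that add atoms: 15 water, O
Why: Enzymatic ester hydrolysis is expected to take the unbranched ester next to CH2 in preference to the α-methyl-branched one and does not touch the stereocentre.

Step 12
Reactants: 21 13S-methyl lactone (9R,10R,11R,12S,13S); 23 (3S)-4-methoxy-3-methyl-4-oxobutanoic acid
Product: 25 C3-acylated keto ester (9R,10R,11R,12S,13S,20S), via mixed trifluoroacetic anhydride 24 (not isolated)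
Conditions: 23 (1.3 equiv), (CF3CO)2O (1.3 equiv), CH2Cl2, 0 °C; then 21, −20 to 0 °C
Reagents that add atoms: 23 (3S)-4-methoxy-3-methyl-4-oxobutanoic acid, COC(=O)[C@@H](C)CC(=O)O
Why: Friedel–Crafts acylation of the electron-rich pyrrole by the mixed anhydride at C3, the only free α-position and far more nucleophilic than C2, under conditions without base so that C13 is not epimerized.

Step 13
Reactants: 25 C3-acylated keto ester (9R,10R,11R,12S,13S,20S)
Product: 27 target CNP0232452.1 (9R,10R,11R,12S,13S,18R,20S), via (18R)-hydroxy ester 26 (not isolated)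
Conditions: (S)-2-methyl-CBS-oxazaborolidine (20 mol%), catecholborane (1.5 equiv), PhMe, −78 to −40 °C; then MeOH, pH 7 buffer; then PhMe, 50 °C
Reagents that add atoms: none
Why: CBS reduction with the pyrrolyl group as the large and the CH2 chain as the small ketone substituent should give the 18R alcohol under reagent control, and the γ-hydroxy ester then closes the appended lactone with retention at C18 under neutral conditions.

**Compound list**
1 | 1H-pyrrole-3-carbaldehyde | O=Cc1cc[nH]c1 | starting material
2 | 1,5-dibromopentane | BrCCCCCBr | starting material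
3 | 1-(5-bromopentyl)-1H-pyrrole-3-carbaldehyde | O=Cc1ccn(CCCCCBr)c1 | intermediate
4 | 6,7,8,9-tetrahydro-5H-pyrrolo[1,2-a]azepine-1-carbaldehyde | O=Cc1ccn2CCCCCc12 | intermediate
5 | (triphenyl-λ5-phosphanylidene)acetaldehyde | O=CC=P(c1ccccc1)(c1ccccc1)c1ccccc1 | starting material
6 | (2E)-3-(6,7,8,9-tetrahydro-5H-pyrrolo[1,2-a]azepin-1-yl)prop-2-enal | O=C/C=C/c1ccn2CCCCCc12 | intermediate
7 | propanal | CCC=O | starting material
8 | nitromethane | C[N+](=O)[O-] | starting material
9 | 1-nitrobutan-2-ol (racemic, not isolated) | CCC(O)C[N+](=O)[O-] | intermediate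
10 | (1E)-1-nitrobut-1-ene | CC/C=C/[N+](=O)[O-] | intermediate
11 | trienamine of 6 with (R)-diphenylprolinol trimethylsilyl ether: N–CH=CH–CH= unit on C1 of a 1H-pyrrole-2,3-diylidene whose second exocyclic double bond is C9=C9a in the azepine ring (not isolated) | C[Si](C)(C)OC(c1ccccc1)(c1ccccc1)[C@H]1CCCN1/C=C/C=C1\C=CN2CCCCC=C12 | intermediate
12 | nitro aldehyde (9R,10S,11R,12R): cyclohexane fused to pyrrole C1–C9a; ethyl on C10 cis to C8, nitro on C11 trans to ethyl, CH2CHO on C12 cis to C8 | CC[C@@H]1[C@@H]([N+](=O)[O-])[C@H](CC=O)c2ccn3c2[C@@H]1CCCC3 | intermediate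
13 | methanol | CO | starting material
14 | nitro methyl ester (9R,10S,11R,12R), CH2CO2Me on C12 | CC[C@@H]1[C@@H]([N+](=O)[O-])[C@H](CC(=O)OC)c2ccn3c2[C@@H]1CCCC3 | intermediate
15 | water | O | starting material
16 | C11 keto ester (9R,10S,12R), kinetic diastereomer (not isolated) | CC[C@@H]1C(=O)[C@H](CC(=O)OC)c2ccn3c2[C@@H]1CCCC3 | intermediate
17 | C11 keto ester (9R,10R,12S), ethyl trans to C8 and cis to CH2CO2Me | CC[C@H]1C(=O)[C@@H](CC(=O)OC)c2ccn3c2[C@@H]1CCCC3 | intermediate
18 | tetracyclic lactone (9R,10R,11R,12S), cis-fused, C11–O cis to ethyl, no C15 | CC[C@H]1[C@H]2OC(=O)C[C@H]2c2ccn3c2[C@@H]1CCCC3 | intermediate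
19 | iodomethane | CI | starting material
20 | 13R-methyl lactone (9R,10R,11R,12S,13R), methyl trans to C1 | CC[C@H]1[C@H]2OC(=O)[C@H](C)[C@H]2c2ccn3c2[C@@H]1CCCC3 | intermediate
21 | 13S-methyl lactone (9R,10R,11R,12S,13S), methyl cis to C1 | CC[C@H]1[C@H]2OC(=O)[C@@H](C)[C@H]2c2ccn3c2[C@@H]1CCCC3 | intermediate
22 | dimethyl (2S)-2-methylbutanedioate | COC(=O)[C@@H](C)CC(=O)OC | starting material
23 | (3S)-4-methoxy-3-methyl-4-oxobutanoic acid | COC(=O)[C@@H](C)CC(=O)O | intermediate
24 | mixed anhydride of 23 with trifluoroacetic acid (not isolated) | COC(=O)[C@@H](C)CC(=O)OC(=O)C(F)(F)F | intermediate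
25 | keto ester (9R,10R,11R,12S,13S,20S): 21 carrying C(=O)CH2CH(CH3)CO2Me on C3 | CC[C@H]1[C@H]2OC(=O)[C@@H](C)[C@H]2c2cc(C(=O)C[C@H](C)C(=O)OC)n3c2[C@@H]1CCCC3 | intermediate
26 | (18R)-hydroxy ester (not isolated) | CC[C@H]1[C@H]2OC(=O)[C@@H](C)[C@H]2c2cc([C@H](O)C[C@H](C)C(=O)OC)n3c2[C@@H]1CCCC3 | intermediate
27 | CNP0232452.1 (9R,10R,11R,12S,13S,18R,20S) | CC[C@H]1[C@H]2OC(=O)[C@@H](C)[C@H]2c2cc([C@H]3C[C@H](C)C(=O)O3)n3c2[C@@H]1CCCC3 | target

**Step count and risks**
Total: 13 steps. Longest linear sequence: 11 steps (1, 2, 3, 5, 6, 7, 8, 9, 10, 12, 13).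

Steps most likely to fail:

Step 5. Facial discrimination at the remote C9 terminus may be insufficient, or turnover with the bulky amine may be slow enough for the product pyrrole to add to the nitroalkene. Fallback: asymmetric catalysis is replaced by a racemic run and resolution. It sets out from 6 and 10 with pyrrolidine and PhCO2H (20 mol% each) in CHCl3, which should pass through the pyrrolidine trienamine F1 and give 12 together with its mirror-image aldehyde F2. The racemate is esterified under the conditions of step 6 to 14 and its mirror-image ester F3, and these are separated by preparative chromatography on a chiral stationary phase. The fallback comes back to the route at 14.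

Step 10. Proton transfer may be less face-selective than carbon–carbon bond formation, and proton exchange between enolate and product may erode the kinetic ratio. Fallback: C13 is set by hydrogenation instead of protonation. It sets out from 20: LiN(i-Pr)2 then CBr4 at −78 °C should give the tertiary bromide F4 with bromine on the convex face. DBU then eliminates into the methyl group, because the ring hydrogen H-12 is cis to bromine and cannot be anti-periplanar, giving the α-methylene lactone F5. H2 over Pd/C in EtOAc should deliver hydrogen from the convex face and comes back to the route at 21.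

Step 13. The pyrrolylmethyl boron ester may ionize (loss of the C18 oxygen through an azafulvenium ion), or face selectivity may be poor on the electron-rich acyl pyrrole. Fallback: reagent control is replaced by an unselective reduction with separation and recycling. It sets out from 25: NaBH4 with CeCl3·7H2O in MeOH at −20 °C (Luche reduction) should give 26 together with the (18S)-hydroxy ester F6. Warming in PhMe closes both to 27 and the 18-epi lactone F7, which are separated by chromatography. F7 is re-equilibrated at C18 with a trace of camphorsulfonic acid in CH2Cl2 (reversible ionization of the pyrrolylmethyl C–O bond) and separated again, so the fallback comes back to the route at 27.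

**Further compounds**
F1 | step 5 | trienamine of 6 with pyrrolidine (pyrrole-2,3-quinodimethane, not isolated) | C1CCN(C1)/C=C/C=C1\C=CN2CCCCC=C12
F2 | step 5 | mirror-image aldehyde, enantiomer of 12 (9S,10R,11S,12S) | CC[C@H]1[C@H]([N+](=O)[O-])[C@@H](CC=O)c2ccn3c2[C@H]1CCCC3
F3 | step 5 | mirror-image ester, enantiomer of 14 (9S,10R,11S,12S) | CC[C@H]1[C@H]([N+](=O)[O-])[C@@H](CC(=O)OC)c2ccn3c2[C@H]1CCCC3
F4 | step 10 | 13-bromo-13-methyl lactone, bromine on the convex face, methyl cis to C1 | CC[C@H]1[C@H]2OC(=O)[C@](C)(Br)[C@H]2c2ccn3c2[C@@H]1CCCC3
F5 | step 10 | 13-methylene lactone (9R,10R,11R,12R) | CC[C@H]1[C@H]2OC(=O)C(=C)[C@H]2c2ccn3c2[C@@H]1CCCC3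
F6 | step 13 | (18S)-hydroxy ester, C18 epimer of 26 | CC[C@H]1[C@H]2OC(=O)[C@@H](C)[C@H]2c2cc([C@@H](O)C[C@H](C)C(=O)OC)n3c2[C@@H]1CCCC3
F7 | step 13 | 18-epi lactone, C18 epimer of 27 | CC[C@H]1[C@H]2OC(=O)[C@@H](C)[C@H]2c2cc([C@@H]3C[C@H](C)C(=O)O3)n3c2[C@@H]1CCCC3
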